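## The problem

Irisoquin D (11) is a single six-membered carbocycle at the quinone oxidation level, in which C1 and C4 are carbonyls, C2 bears a free hydroxyl, C3 an unbranched icosyl chain, C5 a methoxy group and C6 a hydrogen. There is no stereocentre, ring fusion or stereogenic double bond, so the task reduces to the contiguous oxygenation pattern, the placing of the chain, and telling O2 from O5. The 2-hydroxy enone is a vinylogous acid and the 5-methoxy enone a vinylogous ester: aqueous acid or base exchanges the methoxy group, nucleophiles add at C6, and reduction gives an air-sensitive hydroquinone, so the methyl ether belongs at the end under conditions the quinone tolerates. The C20 chain makes every intermediate waxy and poorly soluble in cold or polar media, which limits cryogenic and aqueous chemistry. The enabling feature is that the demethylated core 10 is a tautomer of a 3-alkylcyclohexane-1,2,4,5-tetraone, in which C1/C2 and C4/C5 are two vicinal dicarbonyl pairs joined through C3 and C6, the only ring carbons that bear carbon or hydrogen. C1–C2 with its flanking C6 and C3 can thus be a 2,3-diketone with two enolisable positions and C4–C5 an oxalate, and C2, C3 and the chain together are the 22 carbons of docosanoic acid (1). Since no redox change separates the tetraone from 10, ring formation can deliver the full oxidation pattern at once.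

## Retrosynthesis

**11 to 10.** The C5 methyl ether is disconnected first, giving dihydroxyquinone 10. Carrying a differentiated oxygen through ring formation would need an unsymmetrical two-carbon electrophile and would turn a symmetric annulation into a regiochemical problem. Left to the end, the icosyl group does the differentiating, because the O1–C1–C6–C5–O5 unit is unhindered and the O2–C2–C3–C4–O4 unit is flanked by the chain. 10 is simpler by one functional-group distinction and is the direct tautomer of the tetraketone. The forward reaction must etherify once, and only on the unit remote from the chain.

**10 to 7 and 8.** The ring is opened at C3–C4 and C5–C6, giving tetracosane-2,3-dione (7) as a four-carbon bis-nucleophile and diethyl oxalate (8) as a two-carbon bis-electrophile. The neighbouring cut (C1–C6 and C3–C4) would pair two different 2-oxo esters, each both nucleophile and electrophile, and a crossed condensation of that kind would be statistical. The chosen cut separates the roles: 8 cannot enolise and is symmetric, and 7 has exactly two enolisable carbons, so either order of acylation gives the same ring. The first acylation gives triketo ester 9, which closes onto its remaining ester. The precursors are an acyclic diketone and a bulk diester; the forward step must favour cross- over self-condensation and reach the cyclic dianion as the thermodynamic product.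

**7 to 6.** The C2 carbonyl of 7 is masked as the enol ether of 2-ethoxytetracos-1-en-3-one (6). Against carrying the free diketone, this keeps the vicinal dicarbonyl out of the organometallic step and lets it appear under mild acid, where the diketone is stable. 6 has the same skeleton but only one carbonyl, and the forward reaction is a plain enol ether hydrolysis.

**6 to 3 and 4.** The bond between the two oxygenated carbons of 6 (ring bond C1–C2) is cut to an acyl cation equivalent, Weinreb amide 3, and an acyl anion equivalent, 1-ethoxyvinyllithium (5) made from ethyl vinyl ether (4). Attaching the chain by enolate alkylation of a smaller diketone equivalent would be sluggish, and alpha-oxidation of a simple long-chain ketone would be regiochemically ambiguous. The acyl anion addition fixes both oxygens and the chain length without ambiguity. The forward reaction needs single addition, which the chelated tetrahedral adduct of 3 provides.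

**3 to 1.** The amide bond is cut to docosanoic acid (1), activated in the flask as acyl imidazole 2. This is a routine step from an inexpensive fatty acid.

## Roads not taken

**Alternative 1: tetronate Michael–Dieckmann annulation.** The ring is cut at C1–C6 and C4–C5. In the forward step the C5 carbanion of tetronate A1 (4-benzyloxy-3-icosylfuran-2(5H)-one) would add to the CH2 of vinyl sulfone A2 (1-methoxyvinyl phenyl sulfone). The resulting sulfonyl carbanion would attack the lactone carbonyl, and loss of the sulfonyl group with aromatisation would give hydroquinone A3.
- Merits: O2 (benzyl) and O5 (methyl) are distinguished from the start, so no selective methylation is needed. The chain can still come from 1, by acylating an ester enolate derived from it with a protected two-carbon hydroxyacyl unit on the way to A1.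
- Weak points: the acceptor A2 is deactivated at its beta carbon by the methoxy group. The alpha-methoxy sulfonyl carbanion is poorly stabilised and must attack a vinylogous carbonate carbonyl. The roles of donor and leaving-group carrier are inverted relative to the phthalide annulations that serve as models, so the step is as untested as the chosen one. A1 and A2 each need several steps, and A3 must still be debenzylated and oxidised.
- Comparison: this road is better on regiochemistry of the oxygen substituents. The chosen plan sets against it about half the step count, no protecting groups, no final oxidation, and a key step under thermodynamic rather than kinetic control.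

**Alternative 2: alkenylcyclobutenone ring expansion.** The ring is cut at C1–C6, with C1–C4 coming from a squaric acid derivative. Heating cyclobutenone A4 would open it to a dienylketene that closes between the ketene carbon and the vinyl CH2, giving hydroquinone A5.
- Merits: this ring expansion is a well-established route to highly oxygenated hydroquinones. O2 and O5 are differentiated by construction. On reliability of the ring-forming step this road is stronger than the chosen plan.
- Weak points: A4 needs the carbinol carbon next to the icosyl-bearing carbon. Direct addition to the corresponding alkoxy alkyl cyclobutenedione goes the other way, to the carbonyl next to the alkoxy-bearing carbon, and would place chain and ring hydrogen meta instead of para. The correct isomer needs both nucleophiles added in sequence with protection and an acid-mediated unravelling, which the acid-labile methoxyvinyl group tolerates poorly. The chain must come in as a primary organolithium reagent at low temperature. The tert-butyl ether must be removed and the hydroquinone oxidised at the end.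
- Comparison: better precedent and better oxygen differentiation, against roughly seven operations with cryogenic organolithium steps. The chosen plan offers five steps from bulk materials and the quinone oxidation level directly, at the price of an untested annulation and a selectivity-dependent last step.

**Alternative 3: photochemical diazo enone–siloxyalkyne benzannulation.** The ring is cut at C3–C4, C1–C2 and C4–C5. Irradiation of diazo enone A6 would give a vinylketene by Wolff rearrangement. Its [2+2] cycloaddition with siloxyalkyne A7, four-electron ring opening and six-electron electrocyclisation would give phenol A8.
- Merits: the benzannulation type is known to be regiocontrolled, and the silyl and methyl ethers are distinct. The step count is about the same as for the chosen plan (one or two steps to each partner, the annulation, oxidation, desilylation), so the chosen plan has no real advantage in length here.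
- Weak points: A8 lacks the C1 oxygen, which must be added by para-oxidation of the phenol. A6 is a light- and acid-sensitive diazo compound carrying a vinylogous ester. A7 needs an ynolate silylation on a long-chain precursor. The key step is photochemical.
- Comparison: this road is better on precedent and on oxygen differentiation. The chosen plan sets against it the absence of diazo compounds and photochemistry, and a ring-forming step that installs all four oxygens at the final oxidation level.

Key step: step 4

Remark on the chemistry: the target and all intermediates of the route are achiral, and 10 and 11 are written as their 1,4-benzoquinone tautomers.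

## Route

Step 1
Reactants: 1 docosanoic acid (behenic acid)
Product: 3 N-methoxy-N-methyldocosanamide, via 1-docosanoylimidazole 2 (not isolated)
Conditions: CDI, THF, 45 °C; then MeNH(OMe)·HCl, 25 °C
Reagents that add atoms: N,O-dimethylhydroxylamine hydrochloride, CNOC.Cl; 1,1'-carbonyldiimidazole, O=C(n1ccnc1)n1ccnc1 (its imidazolyl group is carried by 2 only)
Why: Acyl imidazole formation followed by aminolysis is a standard Weinreb amide synthesis; the imidazole set free buffers the amine hydrochloride, and warm THF keeps the fatty acid in solution.

Step 2
Reactants: 3 N-methoxy-N-methyldocosanamide; 4 ethyl vinyl ether (ethoxyethene)
Product: 6 2-ethoxytetracos-1-en-3-one, via 1-ethoxyvinyllithium 5 (not isolated)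
Conditions: 4, t-BuLi, THF, −78 to 0 °C; then 3, THF, −40 to 0 °C; H2O
Reagents that add atoms: tert-butyllithium, [Li]C(C)(C)C (supplies the lithium of 5 only)
Why: Alpha-lithiation of the vinyl ether gives acyl anion equivalent 5, which adds once to 3 because the N-methoxy-N-methyl adduct stays a lithium chelate until the quench (Weinreb ketone synthesis). The enol ether survives the neutral aqueous work-up.

Step 3
Reactants: 6 2-ethoxytetracos-1-en-3-one
Product: 7 tetracosane-2,3-dione
Conditions: 2 M aq. HCl, THF, 25 °C
Reagents that add atoms: water, O
Why: Acid-catalysed enol ether hydrolysis (protonation at the terminal CH2, addition of water, loss of ethanol) unmasks the second carbonyl. The conjugated ketone slows but does not block protonation, and the diketone has no acid-labile group.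

Step 4
Reactants: 7 tetracosane-2,3-dione; 8 diethyl oxalate
Product: 10 2,5-dihydroxy-3-icosyl-1,4-benzoquinone, via ethyl 2,4,5-trioxohexacosanoate 9 (not isolated)
Conditions: 8 (2.5 equiv), KOC(CH3)3 (4 equiv), THF, 0 °C, slow addition of 7; then 50 °C; aq. HCl, 0 °C
Reagents that add atoms: none
Why: Proposed new method: KOC(CH3)3 deprotonates the C1 methyl of 7 and the enolate is acylated by the non-enolisable diester 8 (ring bond C5–C6), giving 9 as its 2,4-dioxo ester enolate; a second, reversible deprotonation at the chain CH2 (future C3) lets that carbon attack the remaining ester (ring bond C3–C4), and loss of ethoxide gives the tetraketone tautomer of 10, isolated as the dihydroxyquinone after acidification. The closest known reaction types are the double Claisen condensation of oxalic esters with ketones bearing two alpha-methylene groups, which gives cyclopentane-1,2,4-triones by the same acylation–cyclisation sequence, and the base-mediated self-condensation of 2-oxo esters to 3,6-dialkyl-2,5-dihydroxybenzoquinones; a 2,3-diketone as the four-carbon bis-nucleophile has not been shown. The ring closes in a 6-(enolendo)-exo-trig Dieckmann-type mode, with the enolate double bond C2=C3 inside the new ring and the ester carbonyl outside it. All C-acylations are reversible and the dianion of 10, two vinylogous carboxylates in one ring, is the thermodynamic sink, so the product should arrive at the quinone oxidation level without a redox step. No stereocentre is formed. The selectivity needed is cross- over self-condensation, secured by keeping 8 in excess and adding 7 slowly so that its enolate meets oxalate before a second diketone, and by a hindered alkoxide that adds only reluctantly to the diketone carbonyls and so should not trigger benzilic ester rearrangement. Regiochemistry is not at stake, because 8 is symmetric and acylation of the two alpha carbons of 7 in either order leads to the same ring.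

Step 5
Reactants: 10 2,5-dihydroxy-3-icosyl-1,4-benzoquinone
Product: 11 Irisoquin D (2-hydroxy-3-icosyl-5-methoxy-1,4-benzoquinone)
Conditions: MeOH–THF, H2SO4 (cat.), 60 °C
Reagents that add atoms: methanol, CO
Why: Acid-catalysed addition–elimination of methanol on a vinylogous carboxylic acid (vinylogous Fischer esterification) is a known way to mono-methylate 3-alkyl-2,5-dihydroxy-1,4-benzoquinones. The unsubstituted O1–C1–C6–C5–O5 unit is attacked at C5 (attack at C1 gives the same compound after tautomerism). Both ends of the O2–C2–C3–C4–O4 unit are flanked by the icosyl-bearing C3, and an ether there would be twisted out of conjugation, so the second etherification should be much slower.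

## Compound list

1 | docosanoic acid (behenic acid) | CCCCCCCCCCCCCCCCCCCCCC(=O)O | starting material
2 | 1-docosanoylimidazole (1-(1H-imidazol-1-yl)docosan-1-one) | CCCCCCCCCCCCCCCCCCCCCC(=O)n1ccnc1 | intermediate
3 | N-methoxy-N-methyldocosanamide | CCCCCCCCCCCCCCCCCCCCCC(=O)N(C)OC | intermediate
4 | ethyl vinyl ether (ethoxyethene) | C=COCC | starting material
5 | 1-ethoxyvinyllithium | [Li]C(=C)OCC | intermediate
6 | 2-ethoxytetracos-1-en-3-one | CCCCCCCCCCCCCCCCCCCCCC(=O)C(=C)OCC | intermediate
7 | tetracosane-2,3-dione | CCCCCCCCCCCCCCCCCCCCCC(=O)C(C)=O | intermediate
8 | diethyl oxalate | CCOC(=O)C(=O)OCC | starting material
9 | ethyl 2,4,5-trioxohexacosanoate | CCOC(=O)C(=O)CC(=O)C(=O)CCCCCCCCCCCCCCCCCCCCC | intermediate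
10 | 2,5-dihydroxy-3-icosylcyclohexa-2,5-diene-1,4-dione (2,5-dihydroxy-3-icosyl-1,4-benzoquinone) | CCCCCCCCCCCCCCCCCCCCC1=C(O)C(=O)C=C(O)C1=O | intermediate
11 | Irisoquin D, 2-hydroxy-3-icosyl-5-methoxycyclohexa-2,5-diene-1,4-dione | CCCCCCCCCCCCCCCCCCCCC1=C(O)C(=O)C=C(OC)C1=O | target

## Step count and least certain steps

Total step count: 5. Longest linear sequence: 5 steps (1 to 3 to 6 to 7 to 10 to 11).

**Step 4 (key step, proposed new method).**
- What may go wrong: base-mediated self-aldol condensation of the diketone may outrun the first acylation. A second intermolecular oxalylation of the mono-adduct at the chain CH2 may compete with ring closure while oxalate is in excess. The mono-adduct enolate may close through oxygen instead of carbon, or may fail to reach the geometry needed for closure. All of these would drain material before the cyclic dianion can act as a sink.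
- Fallback (known chemistry): the approach changes from building the ring to alkylating a preformed dihydroxyquinone ring. The fallback sets out from 1 and returns at 10. That chemistry brings the chain in as a C20 aldehyde, so the C22 acid is first shortened by two carbons. Oxidative decarboxylation of 1 with Pb(OAc)4 and Cu(OAc)2 (cat.) in benzene–pyridine at 80 °C (Kochi reaction) should give henicos-1-ene F1. Ozonolysis of the terminal alkene of F1 (O3, CH2Cl2, −40 °C; then Me2S) should give icosanal F2. F2 would then be combined with an excess of purchased 2,5-dihydroxy-1,4-benzoquinone F3, L-proline (cat.) and diethyl 2,6-dimethyl-1,4-dihydropyridine-3,5-dicarboxylate (Hantzsch ester) in CH2Cl2 at 25 °C. Knoevenagel condensation of F2 at a free ring CH of F3, followed by transfer hydrogenation of the alkylidene intermediate (three-component reductive alkylation of a hydroxyquinone), should give 10, where the route is rejoined for step 5.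

**Step 5.**
- What may go wrong: mono-selectivity may be lost as etherification runs on to the hindered unit, or the reaction may stall because the C20 quinone dissolves poorly in methanol.
- Fallback: this sets out from 10 and returns at 11 without a new intermediate. It changes the bond formed (O–CH3 instead of C5–O) and the basis of selectivity. 10 would be converted to its dianion with excess K2CO3 in DMF and treated with one equivalent of (CH3O)2SO2 at 0 °C, then acidified. The dianion is far more nucleophilic than the mono-anion left after one alkylation, so methylation should stop after one methyl. The oxygens of the unsubstituted unit are the accessible ones, and the hard electrophile favours oxygen over C6.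

**Step 2.**
- What may go wrong: addition may be incomplete because 3 crystallises from THF at low temperature, or the basic vinyllithium may deprotonate the amide alpha to the carbonyl instead of adding.
- Fallback: this sets out from 3 and returns at 7. The second carbonyl is unveiled by oxidative cleavage instead of enol ether hydrolysis. CH2=C(CH3)MgBr in THF at 0 °C should convert 3 into 2-methyltetracos-1-en-3-one F4. Ozonolysis of the 1,1-disubstituted alkene of F4 (O3, CH2Cl2, −40 °C; then Me2S) should give 7.

## Further compounds

F1 | step 4 | henicos-1-ene | CCCCCCCCCCCCCCCCCCCC=C
F2 | step 4 | icosanal | CCCCCCCCCCCCCCCCCCCC=O
F3 | step 4 | 2,5-dihydroxy-1,4-benzoquinone | O=C1C=C(O)C(=O)C=C1O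
F0 | step 5 | none | none
F4 | step 2 | 2-methyltetracos-1-en-3-one | CCCCCCCCCCCCCCCCCCCCCC(=O)C(C)=C
A1 | alternative 1 | 4-(benzyloxy)-3-icosylfuran-2(5H)-one | CCCCCCCCCCCCCCCCCCCCC1=C(OCc2ccccc2)COC1=O
A2 | alternative 1 | (1-methoxyethenyl)sulfonylbenzene (1-methoxyvinyl phenyl sulfone) | C=C(OC)S(=O)(=O)c1ccccc1
A3 | alternative 1 | 2-(benzyloxy)-3-icosyl-5-methoxybenzene-1,4-diol | CCCCCCCCCCCCCCCCCCCCc1c(O)c(OC)cc(O)c1OCc1ccccc1
A4 | alternative 2 | 2-tert-butoxy-4-hydroxy-3-icosyl-4-(1-methoxyethenyl)cyclobut-2-en-1-one (racemic) | CCCCCCCCCCCCCCCCCCCCC1=C(OC(C)(C)C)C(=O)C1(O)C(=C)OC
A5 | alternative 2 | 2-tert-butoxy-3-icosyl-5-methoxybenzene-1,4-diol | CCCCCCCCCCCCCCCCCCCCc1c(O)c(OC)cc(O)c1OC(C)(C)C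
A6 | alternative 3 | (E)-1-diazo-4-methoxybut-3-en-2-one | CO/C=C/C(=O)C=[N+]=[N-]
A7 | alternative 3 | (docos-1-yn-1-yloxy)tri(propan-2-yl)silane | CCCCCCCCCCCCCCCCCCCCC#CO[Si](C(C)C)(C(C)C)C(C)C
A8 | alternative 3 | 2-icosyl-6-methoxy-3-[tri(propan-2-yl)silyloxy]phenol | CCCCCCCCCCCCCCCCCCCCc1c(O)c(OC)ccc1O[Si](C(C)C)(C(C)C)C(C)C
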